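If I wanted to know before any run which flask would lead, I had to count how often the open intermediate got a chance to couple, so I counted that.

| setting | larch | alder | ash | maple |
|---|---|---|---|---|
| starting material | 20 mM | 20 mM | 20 mM | 20 mM |
| capture agent | 2.00 mM | 2.00 mM | 2.00 mM | 2.00 mM |
| gas | 2.9 mM (held) | 2.9 mM (held) | 2.9 mM (held) | 2.9 mM (held) |
| temperature | 25 °C | 75 °C | 50 °C |  |
| time | 50 min | 50 min | 50 min | 50 min |
| remark |  |  |  | at 25 °C until 15 min, from then on at 75 °C |

    starting material ⇌ open intermediate (K1 = 0.87, k1 = 0.083 min⁻¹, Ea1 = 76.0 kJ mol⁻¹, ΔH1 = 8.00 kJ mol⁻¹)
    partner → second intermediate (k2 = 0.27 min⁻¹, Ea2 = 78.0 kJ mol⁻¹)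
    open intermediate + second intermediate ⇌ target (K3 = 1500 L mol⁻¹, k3 = 2.4 L mol⁻¹ min⁻¹, Ea3 = 49.0 kJ mol⁻¹, ΔH3 = −24.0 kJ mol⁻¹)
    2 open intermediate → homo product (k4 = 0.091 L mol⁻¹ min⁻¹, Ea4 = 54.0 kJ mol⁻¹)
    second intermediate + capture agent → trapped intermediate (k5 = 3.4 L mol⁻¹ min⁻¹, Ea5 = 50.0 kJ mol⁻¹)
    gas ⇌ partner, rate k6*(csat - [partner]) (k6 = 0.37 min⁻¹, csat = 2.9 mM)
    (constants at 25 °C)

- in percentages every species weighs as the starting material in it: one homo product counts as two
- where a step has two of a species, its rate is k times that concentration squared, and two are used at each turn
- at the start none of partner is dissolved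
- the constants hold at 25 °C; other temperatures follow from the activation energies and enthalpies

- which flask leads in amount of target, in percent of the starting material charged ("all alike" within 1.5 percentage points) (larch / alder / ash / maple / all alike)
- how much target is there at the end, in percent of the starting material charged: larch
- how much target is there at the end, in percent of the starting material charged: alder
- how much target is there at the end, in percent of the starting material charged: ash
- how much target is there at the end, in percent of the starting material charged: maple

I started with larch. Partner dissolves and turns into second intermediate, and once those two steps balance, second intermediate arrives at a steady rate s = 0.453 mM min⁻¹. Coupling and capture draw it off. With the open intermediate and the capture agent frozen at their opening amounts, that draw is pseudo-first-order, with rate constant λ = 0.0291 min⁻¹. So c(second intermediate) climbs towards s/λ.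

Starting material and open intermediate form one pool in larch, because they relax far faster than the time asked, in 3.89 min. The open share of that pool is f = 0.465. I called N the coupling turnovers: f times the coupling constant times the time integral of c(second intermediate), which is the number of lives of the pool spent on coupling by time t. The formula is N = f·k·(s/λ)·(t − (1 − e^(−λt))/λ), and in larch it came to 0.411. The coupled fraction is then 1 − e^(−N).

I added one more column, h: the rate at which homo coupling eats open intermediate at the start, divided by s. Each flask's constants were taken at its own temperature.

| flask | s | λ | N | coupled | h |
|---|---|---|---|---|---|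
| larch | 0.453 mM min⁻¹ | 0.0291 min⁻¹ | 0.411 | 33.7 % | 0.0348 |
| ash | 0.958 mM min⁻¹ | 0.149 min⁻¹ | 1.62 | 80.2 % | 0.114 |
| alder | 1.06 mM min⁻¹ | 0.599 min⁻¹ | 2.03 | 86.9 % | 0.530 |

Reading the first row, larch spent less than one life of its pool, so it stood unfinished at the end of the time. Reading down the N column, alder counted more turnovers than ash, but N counts forward coupling and takes no account of target going back. The h column pointed the other way, with alder's opening homo coupling running harder against its delivery than ash's. Dividing the coupled fraction by 1 + h, a rough step, left ash 72.0 % and alder 56.8 %, so I committed to ash. Maple changes its constants at 15 min, so it got no row and I left it unreckoned.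

The forecast also chose ash, with larch 30 %, alder 68 %, ash 76 % and maple 71 %. For ash it said the coupling was “fast enough without those penalties being severe”. Its numbers differed from mine, most of all for alder.

The simulation put ash first, with larch 31.1 %, alder 66.9 %, ash 81.4 % and maple 72.1 %, so the forecast stood 5.4 percentage points below ash. My larch count of 0.411 had meant 33.7 % against that 31.1 %. Then I took the same larch, amounts and temperature held, and read it at 80 min. The same formula gave N = 0.850, so 57.3 % coupled. The reading there was 57.1 % target, with 24.0 % starting material, 16.2 % open intermediate and 2.72 % homo product.

(The numbers of this flask come from no measurement; the result is computed.)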